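**Retrosynthetic overview**

1. Target 21 is a flavan-3-ol unit (benzo ring A, catechol ring B, pyran ring C; 2R,3R,4S, i.e. 2,3-cis, 3,4-trans) joined through C4 to C5 of a 3,7,8,3',4'-pentahydroxyflavone (benzo ring D, catechol ring E, pyranone ring F). The end game is hydrogenolysis of ten benzyl ethers, after pyranone ring F has been built last on ring D (Br → benzyloxyacetyl, chelation-controlled ortho debenzylation, Baker–Venkataraman-type aroylation and cyclodehydration).
2. Key disconnection: C4–C4a of ring C. The pyran ring is closed by 6-endo Friedel–Crafts opening of a trans C3–C4 oxirane by ring A of a 2,3-bis(benzyloxy)phenyl ether; C3 keeps its oxygen and C4 is inverted.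
3. Enabling feature: on ring A, C4a is the only free carbon ortho to O1 (C8 carries oxygen) and it lies para to the C7 oxygen. C4 is benzylic to ring D, and the trans C3–OH/C4–aryl relation is what anti opening of a trans epoxide delivers.
4. The epoxy ether comes from Mitsunobu inversion of an erythro epoxy alcohol with 2,3-bis(benzyloxy)phenol (sets C2 cis to C3–O). The epoxy alcohol comes from Sharpless kinetic resolution of the allylic alcohol of a Claisen–Schmidt chalcone that already joins rings B and D.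
5. Ring order: aromatic rings A, B, D, E are bought → oxirane (step 4) → pyran ring C (step 7) → pyranone ring F (step 12).

Key step: step 7

Assumption: the benzyl-protected building blocks 1, 3, 7, 13 and 17 are taken as commercial.
Remark: in 11, 12 and F3 the C4 descriptor reads 4R only because bromine raises the CIP rank of ring D; the spatial arrangement is that of 4S in 14–21.

**Route**

Step 1
Reactants: 1 3,4,5-tris(benzyloxy)benzaldehyde
Product: 2 2-bromo-3,4,5-tris(benzyloxy)benzaldehyde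
Conditions: NBS (1.05 equiv), MeCN, 0 °C to rt, dark
Reagents that add atoms: N-bromosuccinimide, O=C1CCC(=O)N1Br
Why: Electrophilic aromatic bromination; the two free ring positions are equivalent and each is ortho and para to a benzyloxy group, so a polar solvent in the dark should give the ring bromide without touching the benzylic CH2 groups.

Step 2
Reactants: 2 2-bromo-3,4,5-tris(benzyloxy)benzaldehyde; 3 1-[3,4-bis(benzyloxy)phenyl]ethan-1-one
Product: 4 (E)-1-[3,4-bis(benzyloxy)phenyl]-3-[2-bromo-3,4,5-tris(benzyloxy)phenyl]prop-2-en-1-one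
Conditions: aq. KOH (0.5 equiv), EtOH/THF, rt
Reagents that add atoms: none
Why: Claisen–Schmidt aldol condensation; the acetophenone enolate adds to the non-enolisable aldehyde and E1cB dehydration should give the conjugated (E)-enone, which joins rings B and D through the future C2–C3–C4 chain.

Step 3
Reactants: 4 (E)-chalcone
Product: 5 rac-(E)-1-[3,4-bis(benzyloxy)phenyl]-3-[2-bromo-3,4,5-tris(benzyloxy)phenyl]prop-2-en-1-ol
Conditions: NaBH4, CeCl3·7H2O, MeOH/THF, 0 °C
Reagents that add atoms: none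
Why: Luche reduction; CeCl3-assisted NaBH4 should deliver hydride 1,2 to the enone and give the racemic allylic alcohol with the (E)-alkene intact.

Step 4
Reactants: 5 racemic allylic alcohol
Product: 6 (S)-[3,4-bis(benzyloxy)phenyl][(2S,3S)-3-[2-bromo-3,4,5-tris(benzyloxy)phenyl]oxiran-2-yl]methanol
Conditions: Ti(OiPr)4 (1.0 equiv), L-(+)-diisopropyl tartrate (1.2 equiv), t-BuOOH (0.55 equiv, in decane), 4 Å molecular sieves, CH2Cl2, −20 °C
Reagents that add atoms: tert-butyl hydroperoxide, CC(C)(C)OO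
Why: Sharpless kinetic resolution; with L-(+)-tartrate the (R)-enantiomer of 5 should be epoxidised fast, on the alkene face that this tartrate selects for (E)-allylic alcohols (the (2S,3S)-3-arylglycidol sense) and erythro to the carbinol, so the two oxirane centres and the carbinol centre are set together while the slow enantiomer stays unreacted and is removed by chromatography.

Step 5
Reactants: 7 2,3-bis(benzyloxy)benzaldehyde
Product: 9 2,3-bis(benzyloxy)phenol, via aryl formate 8 (not isolated)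
Conditions: mCPBA, CH2Cl2, rt; then K2CO3 (0.2 equiv), MeOH, rt
Reagents that add atoms: 3-chloroperoxybenzoic acid, OOC(=O)c1cccc(Cl)c1
Why: Dakin-type Baeyer–Villiger oxidation; the electron-rich aryl group migrates to oxygen and the resulting formate is methanolysed to the phenol.

Step 6
Reactants: 6 erythro epoxy alcohol; 9 2,3-bis(benzyloxy)phenol
Product: 10 (2R,3S)-2-{(R)-[3,4-bis(benzyloxy)phenyl][2,3-bis(benzyloxy)phenoxy]methyl}-3-[2-bromo-3,4,5-tris(benzyloxy)phenyl]oxirane
Conditions: PPh3 (1.5 equiv), DIAD (1.5 equiv), toluene, 0 °C to rt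
Reagents that add atoms: none
Why: Mitsunobu etherification; SN2 attack of the phenol on the activated carbinol should invert the benzylic centre (the future C2, S to R) and give the threo aryl ether required for a 2,3-cis flavan, the oxirane being a spectator.

Step 7
Reactants: 10 threo epoxy aryl ether
Product: 11 (2R,3R,4R)-7,8-bis(benzyloxy)-2-[3,4-bis(benzyloxy)phenyl]-4-[2-bromo-3,4,5-tris(benzyloxy)phenyl]-3,4-dihydro-2H-chromen-3-ol
Conditions: BF3·OEt2 (0.2 equiv), CH2Cl2, −78 to −40 °C; Et3N quench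
Reagents that add atoms: none
Why: BF3 coordinates the oxirane oxygen, the benzylic C4–O bond lengthens, and the free ortho carbon of the 2,3-bis(benzyloxy)phenoxy ring (the future C4a) attacks C4 from the rear before rearomatisation; this is an intramolecular Friedel–Crafts epoxy–arene cyclisation of the kind that turns trans-3-arylglycidyl aryl ethers into trans-4-arylchroman-3-ols. Ring C closes in the 6-endo-tet mode at the benzylic carbon, whereas attack at C3 would be a 5-exo closure without benzylic activation and ring B could only close a strained 5-endo indane. C4 is set by inversion of the ring-D-bearing oxirane carbon, so the trans epoxide geometry alone fixes the 3,4-trans relation, while C3 keeps its oxygen and configuration and C2 comes unchanged from step 6 (2,3-cis). Site selectivity on ring A needs no control because the other ortho position carries a benzyloxy group and the attacking carbon is para to the C7 ether oxygen. The competing 1,2-hydride shift to a C3 ketone should be held back by the low temperature and by the high nucleophilicity of this doubly activated carbon, and the ortho bromine and twisted para benzyloxy group of ring D keep cation character modest, which favours stereospecific SN2-like opening.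

Step 8
Reactants: 11 bromo chroman-3-ol
Product: 12 (2R,3R,4R)-3,7,8-tris(benzyloxy)-2-[3,4-bis(benzyloxy)phenyl]-4-[2-bromo-3,4,5-tris(benzyloxy)phenyl]-3,4-dihydro-2H-chromene
Conditions: NaH, BnBr, n-Bu4NI (cat.), DMF, 0 °C to rt
Reagents that add atoms: benzyl bromide, BrCc1ccccc1
Why: Williamson etherification of the C3 alkoxide, so that the hydroxyl cannot consume organolithium, base or aroyl chloride later; no stereocentre is touched.

Step 9
Reactants: 12 bromo chromane benzyl ether; 13 2-(benzyloxy)-N-methoxy-N-methylacetamide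
Product: 15 2-(benzyloxy)-1-{2,3,4-tris(benzyloxy)-6-[(2R,3R,4S)-3,7,8-tris(benzyloxy)-2-[3,4-bis(benzyloxy)phenyl]-3,4-dihydro-2H-chromen-4-yl]phenyl}ethan-1-one, via aryllithium 14 (not isolated)
Conditions: n-BuLi (1.1 equiv), THF, −78 °C; then 13, −78 to −20 °C; H2O
Reagents that add atoms: none
Why: Bromine–lithium exchange followed by acyl substitution on the Weinreb amide, whose chelated tetrahedral adduct prevents over-addition, should install the benzyloxyacetyl group at the future C4a of the flavonol without touching the stereocentres.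

Step 10
Reactants: 15 benzyloxyacetyl arene
Product: 16 2-(benzyloxy)-1-{3,4-bis(benzyloxy)-2-hydroxy-6-[(2R,3R,4S)-3,7,8-tris(benzyloxy)-2-[3,4-bis(benzyloxy)phenyl]-3,4-dihydro-2H-chromen-4-yl]phenyl}ethan-1-one
Conditions: MgBr2·OEt2 (3 equiv), toluene/Et2O, 60 °C; aqueous work-up
Reagents that add atoms: none
Why: Chelation-controlled ether cleavage; MgBr2 bridges the ketone oxygen and the single ortho benzyloxy oxygen, and bromide should remove only that benzyl group, freeing the phenol that becomes O1 of the flavonol.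

Step 11
Reactants: 17 3,4-bis(benzyloxy)benzoic acid
Product: 18 3,4-bis(benzyloxy)benzoyl chloride
Conditions: (COCl)2, DMF (cat.), CH2Cl2, 0 °C to rt
Reagents that add atoms: oxalyl chloride, O=C(Cl)C(=O)Cl
Why: Acid chloride formation through the chloroiminium species generated from oxalyl chloride and DMF.

Step 12
Reactants: 16 ortho-hydroxy ketone; 18 3,4-bis(benzyloxy)benzoyl chloride
Product: 20 3,7,8-tris(benzyloxy)-2-[3,4-bis(benzyloxy)phenyl]-5-[(2R,3R,4S)-3,7,8-tris(benzyloxy)-2-[3,4-bis(benzyloxy)phenyl]-3,4-dihydro-2H-chromen-4-yl]-4H-chromen-4-one, via 1,3-diketone 19 (not isolated)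
Conditions: LiHMDS (3.2 equiv), THF, −78 °C; 18, −78 °C to rt; aq. HCl; then TsOH·H2O (cat.), toluene, 80 °C
Reagents that add atoms: none
Why: Baker–Venkataraman-type C-aroylation of the ketone enolate (any O-aroylated phenoxide rearranges to the same 1,3-diketone under the excess base) followed by acid-catalysed cyclodehydration should close pyranone ring F as the 3-benzyloxyflavone, the flavan stereocentres being non-enolisable.

Step 13
Reactants: 20 deca-O-benzyl biflavonoid
Product: 21 2-(3,4-dihydroxyphenyl)-5-[(2R,3R,4S)-2-(3,4-dihydroxyphenyl)-3,7,8-trihydroxy-3,4-dihydro-2H-chromen-4-yl]-3,7,8-trihydroxy-4H-chromen-4-one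
Conditions: H2 (1 atm), Pd(OH)2/C, THF/MeOH, rt; work-up under argon
Reagents that add atoms: none
Why: Hydrogenolysis of all ten benzyl ethers; at 1 atm and room temperature the chromone C2=C3 bond and the benzylic C2–O1 bond of the flavan are expected to survive.

**Compound list**

1 | 3,4,5-tris(benzyloxy)benzaldehyde | O=Cc1cc(OCc2ccccc2)c(OCc2ccccc2)c(OCc2ccccc2)c1 | starting material
2 | 2-bromo-3,4,5-tris(benzyloxy)benzaldehyde | O=Cc1cc(OCc2ccccc2)c(OCc2ccccc2)c(OCc2ccccc2)c1Br | intermediate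
3 | 1-[3,4-bis(benzyloxy)phenyl]ethan-1-one | CC(=O)c1ccc(OCc2ccccc2)c(OCc2ccccc2)c1 | starting material
4 | (E)-1-[3,4-bis(benzyloxy)phenyl]-3-[2-bromo-3,4,5-tris(benzyloxy)phenyl]prop-2-en-1-one | O=C(/C=C/c1cc(OCc2ccccc2)c(OCc2ccccc2)c(OCc2ccccc2)c1Br)c1ccc(OCc2ccccc2)c(OCc2ccccc2)c1 | intermediate
5 | rac-(E)-1-[3,4-bis(benzyloxy)phenyl]-3-[2-bromo-3,4,5-tris(benzyloxy)phenyl]prop-2-en-1-ol | OC(/C=C/c1cc(OCc2ccccc2)c(OCc2ccccc2)c(OCc2ccccc2)c1Br)c1ccc(OCc2ccccc2)c(OCc2ccccc2)c1 | intermediate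
6 | (S)-[3,4-bis(benzyloxy)phenyl][(2S,3S)-3-[2-bromo-3,4,5-tris(benzyloxy)phenyl]oxiran-2-yl]methanol (erythro) | O[C@@H](c1ccc(OCc2ccccc2)c(OCc2ccccc2)c1)[C@@H]1O[C@H]1c1cc(OCc2ccccc2)c(OCc2ccccc2)c(OCc2ccccc2)c1Br | intermediate
7 | 2,3-bis(benzyloxy)benzaldehyde | O=Cc1cccc(OCc2ccccc2)c1OCc1ccccc1 | starting material
8 | 2,3-bis(benzyloxy)phenyl formate | O=COc1cccc(OCc2ccccc2)c1OCc1ccccc1 | intermediate
9 | 2,3-bis(benzyloxy)phenol | Oc1cccc(OCc2ccccc2)c1OCc1ccccc1 | intermediate
10 | (2R,3S)-2-{(R)-[3,4-bis(benzyloxy)phenyl][2,3-bis(benzyloxy)phenoxy]methyl}-3-[2-bromo-3,4,5-tris(benzyloxy)phenyl]oxirane (threo) | c1cc(OCc2ccccc2)c(OCc2ccccc2)c(c1)O[C@H](c1ccc(OCc2ccccc2)c(OCc2ccccc2)c1)[C@@H]1O[C@H]1c1cc(OCc2ccccc2)c(OCc2ccccc2)c(OCc2ccccc2)c1Br | intermediate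
11 | (2R,3R,4R)-7,8-bis(benzyloxy)-2-[3,4-bis(benzyloxy)phenyl]-4-[2-bromo-3,4,5-tris(benzyloxy)phenyl]-3,4-dihydro-2H-chromen-3-ol | Brc1c(OCc2ccccc2)c(OCc2ccccc2)c(OCc2ccccc2)cc1[C@H]1c2ccc(OCc3ccccc3)c(OCc3ccccc3)c2O[C@H](c2ccc(OCc3ccccc3)c(OCc3ccccc3)c2)[C@@H]1O | intermediate
12 | (2R,3R,4R)-3,7,8-tris(benzyloxy)-2-[3,4-bis(benzyloxy)phenyl]-4-[2-bromo-3,4,5-tris(benzyloxy)phenyl]-3,4-dihydro-2H-chromene | Brc1c(OCc2ccccc2)c(OCc2ccccc2)c(OCc2ccccc2)cc1[C@H]1c2ccc(OCc3ccccc3)c(OCc3ccccc3)c2O[C@H](c2ccc(OCc3ccccc3)c(OCc3ccccc3)c2)[C@@H]1OCc1ccccc1 | intermediate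
13 | 2-(benzyloxy)-N-methoxy-N-methylacetamide | CON(C)C(=O)COCc1ccccc1 | starting material
14 | {2,3,4-tris(benzyloxy)-6-[(2R,3R,4S)-3,7,8-tris(benzyloxy)-2-[3,4-bis(benzyloxy)phenyl]-3,4-dihydro-2H-chromen-4-yl]phenyl}lithium | [Li]c1c(OCc2ccccc2)c(OCc2ccccc2)c(OCc2ccccc2)cc1[C@H]1c2ccc(OCc3ccccc3)c(OCc3ccccc3)c2O[C@H](c2ccc(OCc3ccccc3)c(OCc3ccccc3)c2)[C@@H]1OCc1ccccc1 | intermediate
15 | 2-(benzyloxy)-1-{2,3,4-tris(benzyloxy)-6-[(2R,3R,4S)-3,7,8-tris(benzyloxy)-2-[3,4-bis(benzyloxy)phenyl]-3,4-dihydro-2H-chromen-4-yl]phenyl}ethan-1-one | O=C(COCc1ccccc1)c1c(OCc2ccccc2)c(OCc2ccccc2)c(OCc2ccccc2)cc1[C@H]1c2ccc(OCc3ccccc3)c(OCc3ccccc3)c2O[C@H](c2ccc(OCc3ccccc3)c(OCc3ccccc3)c2)[C@@H]1OCc1ccccc1 | intermediate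
16 | 2-(benzyloxy)-1-{3,4-bis(benzyloxy)-2-hydroxy-6-[(2R,3R,4S)-3,7,8-tris(benzyloxy)-2-[3,4-bis(benzyloxy)phenyl]-3,4-dihydro-2H-chromen-4-yl]phenyl}ethan-1-one | O=C(COCc1ccccc1)c1c(O)c(OCc2ccccc2)c(OCc2ccccc2)cc1[C@H]1c2ccc(OCc3ccccc3)c(OCc3ccccc3)c2O[C@H](c2ccc(OCc3ccccc3)c(OCc3ccccc3)c2)[C@@H]1OCc1ccccc1 | intermediate
17 | 3,4-bis(benzyloxy)benzoic acid | OC(=O)c1ccc(OCc2ccccc2)c(OCc2ccccc2)c1 | starting material
18 | 3,4-bis(benzyloxy)benzoyl chloride | ClC(=O)c1ccc(OCc2ccccc2)c(OCc2ccccc2)c1 | intermediate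
19 | 2-(benzyloxy)-1-[3,4-bis(benzyloxy)phenyl]-3-{3,4-bis(benzyloxy)-2-hydroxy-6-[(2R,3R,4S)-3,7,8-tris(benzyloxy)-2-[3,4-bis(benzyloxy)phenyl]-3,4-dihydro-2H-chromen-4-yl]phenyl}propane-1,3-dione (C2 of the dione unassigned, keto–enol mixture) | O=C(C(OCc1ccccc1)C(=O)c1ccc(OCc2ccccc2)c(OCc2ccccc2)c1)c1c(O)c(OCc2ccccc2)c(OCc2ccccc2)cc1[C@H]1c2ccc(OCc3ccccc3)c(OCc3ccccc3)c2O[C@H](c2ccc(OCc3ccccc3)c(OCc3ccccc3)c2)[C@@H]1OCc1ccccc1 | intermediate
20 | 3,7,8-tris(benzyloxy)-2-[3,4-bis(benzyloxy)phenyl]-5-[(2R,3R,4S)-3,7,8-tris(benzyloxy)-2-[3,4-bis(benzyloxy)phenyl]-3,4-dihydro-2H-chromen-4-yl]-4H-chromen-4-one | O=c1c(OCc2ccccc2)c(-c2ccc(OCc3ccccc3)c(OCc3ccccc3)c2)oc2c(OCc3ccccc3)c(OCc3ccccc3)cc([C@H]3c4ccc(OCc5ccccc5)c(OCc5ccccc5)c4O[C@H](c4ccc(OCc5ccccc5)c(OCc5ccccc5)c4)[C@@H]3OCc3ccccc3)c12 | intermediate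
21 | 2-(3,4-dihydroxyphenyl)-5-[(2R,3R,4S)-2-(3,4-dihydroxyphenyl)-3,7,8-trihydroxy-3,4-dihydro-2H-chromen-4-yl]-3,7,8-trihydroxy-4H-chromen-4-one | O=c1c(O)c(-c2ccc(O)c(O)c2)oc2c(O)c(O)cc([C@H]3c4ccc(O)c(O)c4O[C@H](c4ccc(O)c(O)c4)[C@@H]3O)c12 | target

**Step count and risks**

Total steps: 13. Longest linear sequence: 11 steps (steps 1, 2, 3, 4, 6, 7, 8, 9, 10, 12, 13; compound 1 to 21). By design, the kinetic resolution in step 4 converts at most half of 5.

Step 7 (key cyclisation). What may go wrong: the BF3-opened oxirane may undergo a 1,2-hydride shift to a C3 ketone before ring A traps it, or it may open through a long-lived benzylic cation with loss of the 3,4-trans relation. Fallback (neighbouring-group-controlled two-stage closure), setting out from 10: acid-catalysed methanolysis (camphorsulfonic acid, MeOH/CH2Cl2, 0 °C) opens the oxirane at the benzylic carbon to the 3-methoxypropan-2-ol F1. Acetylation (Ac2O, pyridine, DMAP) gives the 3-methoxypropan-2-yl acetate F2. TMSOTf (CH2Cl2, −78 °C) then ionises the benzylic methyl ether with participation of the neighbouring acetate; the trans-disubstituted dioxolanylium ion is favoured and ring A opens it from the opposite face, which should give the 3,4-trans chroman-3-yl acetate F3 whatever the C4 configuration of F2. K2CO3 in MeOH removes the acetate and the route is rejoined at 11.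

Step 6 (Mitsunobu etherification). What may go wrong: with the hindered, weakly acidic phenol the activated benzylic alcohol may be diverted to elimination or to N-alkylation of the reduced azodicarboxylate, or it may ionise with erosion of the inversion. Fallback (Mukaiyama oxidation–reduction condensation through an isolated phosphorus ester), setting out from 6: Ph2PCl, Et3N and DMAP in CH2Cl2 give the diphenylphosphinite F4. With phenol 9 and 2,6-dimethyl-1,4-benzoquinone in CH2Cl2 at room temperature, F4 should give the aryl ether with inversion, and the route is rejoined at 10.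

Step 9 (aryllithium acylation). What may go wrong: proton transfer from the enolisable Weinreb amide to the hindered aryllithium (flanked by a benzyloxy group and the chromanyl group) may return the debrominated arene instead of the ketone. Fallback (addition to an aldehyde, then oxidation), setting out from 12: bromine–lithium exchange (n-BuLi, THF, −78 °C), transmetallation with anhydrous CeCl3 and addition to 2-(benzyloxy)acetaldehyde give the 2-(benzyloxy)-1-arylethan-1-ol F5 as a mixture of carbinol epimers. Dess–Martin periodinane (CH2Cl2, rt) oxidises F5 and the route is rejoined at 15.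

Further compounds
F1 | step 7 | (1R,2R)-1-[3,4-bis(benzyloxy)phenyl]-1-[2,3-bis(benzyloxy)phenoxy]-3-[2-bromo-3,4,5-tris(benzyloxy)phenyl]-3-methoxypropan-2-ol (C3 unassigned) | c1cc(OCc2ccccc2)c(OCc2ccccc2)c(c1)O[C@H](c1ccc(OCc2ccccc2)c(OCc2ccccc2)c1)[C@H](O)C(OC)c1cc(OCc2ccccc2)c(OCc2ccccc2)c(OCc2ccccc2)c1Br
F2 | step 7 | (1R,2R)-1-[3,4-bis(benzyloxy)phenyl]-1-[2,3-bis(benzyloxy)phenoxy]-3-[2-bromo-3,4,5-tris(benzyloxy)phenyl]-3-methoxypropan-2-yl acetate (C3 unassigned) | c1cc(OCc2ccccc2)c(OCc2ccccc2)c(c1)O[C@H](c1ccc(OCc2ccccc2)c(OCc2ccccc2)c1)[C@H](OC(C)=O)C(OC)c1cc(OCc2ccccc2)c(OCc2ccccc2)c(OCc2ccccc2)c1Br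
F3 | step 7 | (2R,3R,4R)-7,8-bis(benzyloxy)-2-[3,4-bis(benzyloxy)phenyl]-4-[2-bromo-3,4,5-tris(benzyloxy)phenyl]-3,4-dihydro-2H-chromen-3-yl acetate | Brc1c(OCc2ccccc2)c(OCc2ccccc2)c(OCc2ccccc2)cc1[C@H]1c2ccc(OCc3ccccc3)c(OCc3ccccc3)c2O[C@H](c2ccc(OCc3ccccc3)c(OCc3ccccc3)c2)[C@@H]1OC(C)=O
F4 | step 6 | (S)-[3,4-bis(benzyloxy)phenyl][(2R,3S)-3-[2-bromo-3,4,5-tris(benzyloxy)phenyl]oxiran-2-yl]methyl diphenylphosphinite | c1ccccc1P(c1ccccc1)O[C@@H](c1ccc(OCc2ccccc2)c(OCc2ccccc2)c1)[C@@H]1O[C@H]1c1cc(OCc2ccccc2)c(OCc2ccccc2)c(OCc2ccccc2)c1Br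
F5 | step 9 | 2-(benzyloxy)-1-{2,3,4-tris(benzyloxy)-6-[(2R,3R,4S)-3,7,8-tris(benzyloxy)-2-[3,4-bis(benzyloxy)phenyl]-3,4-dihydro-2H-chromen-4-yl]phenyl}ethan-1-ol (carbinol epimers) | OC(COCc1ccccc1)c1c(OCc2ccccc2)c(OCc2ccccc2)c(OCc2ccccc2)cc1[C@H]1c2ccc(OCc3ccccc3)c(OCc3ccccc3)c2O[C@H](c2ccc(OCc3ccccc3)c(OCc3ccccc3)c2)[C@@H]1OCc1ccccc1
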